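**Retrosynthetic overview** (numbering: lactone O1–C2(=O)–C3–C4(OH)–C5(CH3); side chain C6H2, C7(CH3)(OH), C8–C16, then the aryl ring)
1. C16–aryl: hydroboration and B-alkyl Suzuki coupling of a terminal alkene with 4-iodophenol, last step; the benzene ring is bought.
2. C5–C6 and the lactone C–O bond: chelation-controlled addition of a β-lithio alkoxide (from a chiral 2,2-disubstituted epoxide) to an α-hydroxy methyl ketone made from L-malic acid, lactonising in the same flask. C4 is bought and C5 is set by C4.
3. Key step, C7–C8: light-driven radical addition of the brominated pivalaldehyde acetal of L-lactic acid to nona-1,8-diene, anti to the tert-butyl group. This creates the C7 quaternary carbinol centre from the lactic acid chirality stored in the acetal.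
4. Ring order: the two temporary dioxolanone rings (lactic and malic acid acetals) come first and are opened on the way; the γ-lactone, the only ring built for the target, closes in the fragment union. No protecting group is carried.

Assumption: every compound marked "starting material" in the compound list is bought in the form and configuration shown, and all reagents are commercial.

**Route**

Step 1
Reactants: 1 (S)-lactic acid; 2 pivalaldehyde
Product: 3 (2S,5S)-2-tert-butyl-5-methyl-1,3-dioxolan-4-one
Conditions: TsOH·H2O (cat.), H2SO4 (cat.), pentane, reflux, water separator; recrystallise from pentane/Et2O at −78 °C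
Reagents that add atoms: none
Why: Acid-catalysed acetalisation (Seebach dioxolanone formation) leaves the lactic acid stereocentre untouched and lets it steer the new acetal centre to the cis-(2S,5S) isomer (about 4:1), which is obtained pure by low-temperature crystallisation.

Step 2
Reactants: 3 (2S,5S)-2-tert-butyl-5-methyl-1,3-dioxolan-4-one
Product: 4 (2R,5R)-5-bromo-2-tert-butyl-5-methyl-1,3-dioxolan-4-one
Conditions: NBS (1.1 equiv), AIBN (2 mol %), PhCF3, 85 °C; filter, concentrate, use crude
Reagents that add atoms: N-bromosuccinimide, O=C1CCC(=O)N1Br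
Why: Wohl–Ziegler radical bromination takes the weak captodative C5–H and leaves the tert-butyl-shielded acetal carbon unchanged in space (only its descriptor changes), so the lactic acid chirality is now held by the acetal alone, and the configuration at C5 is irrelevant because the next step passes through the planar radical.

Step 3
Reactants: 4 (2R,5R)-5-bromo-2-tert-butyl-5-methyl-1,3-dioxolan-4-one; 5 nona-1,8-diene
Product: 6 (2S,5R)-2-tert-butyl-5-methyl-5-(non-8-en-1-yl)-1,3-dioxolan-4-one
Conditions: 5 (10 equiv), (TMS)3SiH (1.5 equiv, syringe pump over 6 h), [Ir(dF(CF3)ppy)2(dtbbpy)]PF6 (1 mol %), Na2CO3, PhCF3, 450 nm LEDs, 25 °C; excess 5 distilled off and reused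
Reagents that add atoms: none
Why: Proposed new method: a light-started silyl-radical chain in which (TMS)3Si• takes bromine from the activated tertiary C–Br bond of 4, the planar captodative 4-oxo-1,3-dioxolan-5-yl radical adds through the face anti to the tert-butyl group to a terminal CH2 of the diene (present in tenfold excess to offset the modest rate of this addition), and the secondary alkyl adduct radical is quenched by (TMS)3SiH, which barely reduces the stabilised dioxolanyl radical because the Si–H bond is about as weak as the C–H bond that would form, so the C7–C8 bond and the C7 quaternary centre (5R in 6) are set by the acetal carbon that stores the lactic acid chirality; the closest known chemistry is the silane-mediated photoredox Giese-type addition of alkyl bromides and the anti-selective allylation and deuteration of this same radical, whereas its intermolecular addition to an unactivated alkene to build a quaternary α-hydroxy acid centre is not known.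

Step 4
Reactants: 6 (2S,5R)-2-tert-butyl-5-methyl-5-(non-8-en-1-yl)-1,3-dioxolan-4-one
Product: 7 (2R)-2-methylundec-10-ene-1,2-diol
Conditions: LiAlH4 (1.5 equiv), THF, 0 → 25 °C; H2O, 15% NaOH, H2O work-up
Reagents that add atoms: none
Why: LiAlH4 reduction turns the acylal-type carbonyl into the primary alcohol (the future C6) and releases the pivalaldehyde unit as neopentyl alcohol, while no bond to the quaternary centre is broken (configuration retained) and the isolated alkene is inert.

Step 5
Reactants: 7 (2R)-2-methylundec-10-ene-1,2-diol
Product: 9 (2R)-2-methyl-2-(non-8-en-1-yl)oxirane, via primary tosylate 8 (not isolated)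
Conditions: NaH (2.5 equiv), N-tosylimidazole (1.05 equiv), THF, 0 → 25 °C
Reagents that add atoms: none
Why: Selective sulfonylation of the primary alkoxide followed by intramolecular Williamson etherification by the tertiary alkoxide closes the epoxide without ever breaking the C–O bond at the stereocentre, so its configuration is retained.

Step 6
Reactants: 10 2-[(4S)-2,2-dimethyl-5-oxo-1,3-dioxolan-4-yl]acetic acid
Product: 11 methyl 2-[(4S)-2,2-dimethyl-5-oxo-1,3-dioxolan-4-yl]acetate
Conditions: MeI (1.5 equiv), KHCO3 (1.5 equiv), DMF, 25 °C
Reagents that add atoms: iodomethane, CI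
Why: SN2 O-methylation of the carboxylate under bicarbonate is mild enough to leave the base-labile dioxolanone and the malic acid stereocentre intact.

Step 7
Reactants: 11 methyl 2-[(4S)-2,2-dimethyl-5-oxo-1,3-dioxolan-4-yl]acetate
Product: 12 methyl (3S)-3-hydroxy-4-[methoxy(methyl)amino]-4-oxobutanoate
Conditions: MeNH(OMe)·HCl (1.2 equiv), AlMe3 (1.2 equiv), CH2Cl2, −10 → 0 °C; aq. KNaC4H4O6 (potassium sodium tartrate) work-up
Reagents that add atoms: N,O-dimethylhydroxylamine hydrochloride, CNOC.Cl
Why: Weinreb aminolysis with the dimethylaluminium amide opens the activated dioxolanone carbonyl much faster than the methyl ester, releasing acetone and the free C4 hydroxyl without touching the stereocentre.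

Step 8
Reactants: 12 methyl (3S)-3-hydroxy-4-[methoxy(methyl)amino]-4-oxobutanoate
Product: 13 methyl (3S)-3-hydroxy-4-oxopentanoate
Conditions: MeMgBr (2.2 equiv), THF, −78 → −30 °C; aq. NH4Cl at −30 °C; used at once
Reagents that add atoms: methylmagnesium bromide, C[Mg]Br
Why: Weinreb ketone synthesis, in which the first equivalent deprotonates the hydroxyl and the second gives a chelated tetrahedral magnesium intermediate that collapses to the methyl ketone only on quench, so there is no over-addition, the methyl ester survives at low temperature and the stereocentre is unchanged.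

Step 9
Reactants: 9 (2R)-2-methyl-2-(non-8-en-1-yl)oxirane; 13 methyl (3S)-3-hydroxy-4-oxopentanoate
Product: 17 (4S,5S)-4-hydroxy-5-[(2R)-2-hydroxy-2-methylundec-10-en-1-yl]-5-methyloxolan-2-one, via dilithio alkoxide 14 (not isolated), via chloromagnesium alkoxide 15 (not isolated), via open-chain trihydroxy ester 16 (not isolated)
Conditions: 9 (1.3 equiv), lithium 4,4'-di-tert-butylbiphenylide (2.2 equiv per 9), THF, −78 °C; separately 13, t-BuMgCl (1.0 equiv), THF, −78 °C, cannulated onto the dianion; −78 → 0 °C; aq. NH4Cl; then PPTS (cat.), CH2Cl2, 25 °C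
Reagents that add atoms: none
Why: Reductive lithiation of the 2,2-disubstituted epoxide by the arene radical anion cleaves the primary C–O bond to give β-lithio alkoxide 14 with C7 untouched (Cohen-type epoxide lithiation), which adds to the ketone of magnesium chelate 15 from the face opposite the CH2CO2Me arm (Cram chelate model), making C5 S with C6 cis to the C4 hydroxyl, after which the C5 oxygen closes onto the methyl ester (lactonisation).

Step 10
Reactants: 17 (4S,5S)-4-hydroxy-5-[(2R)-2-hydroxy-2-methylundec-10-en-1-yl]-5-methyloxolan-2-one; 18 4-iodophenol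
Product: 20 (4S,5S)-4-hydroxy-5-[(2R)-2-hydroxy-11-(4-hydroxyphenyl)-2-methylundecyl]-5-methyloxolan-2-one, via B-alkyl borane 19 (not isolated)
Conditions: 9-BBN (3 equiv), THF, 0 → 25 °C; then 18 (1.2 equiv), PdCl2(dppf) (5 mol %), AsPh3 (5 mol %), Cs2CO3 (3 equiv), DMF/THF/H2O, 25 °C; 1 M HCl work-up
Reagents that add atoms: none
Why: Anti-Markovnikov hydroboration of the terminal alkene and room-temperature B-alkyl Suzuki–Miyaura coupling with the aryl iodide form the C16–aryl bond without touching a stereocentre, and any lactone opened by the mild base recloses on acidification.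

**Compound list**
1 | (S)-lactic acid, (2S)-2-hydroxypropanoic acid | C[C@H](O)C(=O)O | starting material
2 | pivalaldehyde, 2,2-dimethylpropanal | CC(C)(C)C=O | starting material
3 | (2S,5S)-2-tert-butyl-5-methyl-1,3-dioxolan-4-one | C[C@@H]1O[C@H](C(C)(C)C)OC1=O | intermediate
4 | (2R,5R)-5-bromo-2-tert-butyl-5-methyl-1,3-dioxolan-4-one (Br trans to tert-butyl) | C[C@]1(Br)O[C@H](C(C)(C)C)OC1=O | intermediate
5 | nona-1,8-diene | C=CCCCCCC=C | starting material
6 | (2S,5R)-2-tert-butyl-5-methyl-5-(non-8-en-1-yl)-1,3-dioxolan-4-one | C[C@]1(CCCCCCCC=C)O[C@H](C(C)(C)C)OC1=O | intermediate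
7 | (2R)-2-methylundec-10-ene-1,2-diol | C[C@@](O)(CCCCCCCC=C)CO | intermediate
8 | (2R)-2-hydroxy-2-methylundec-10-en-1-yl 4-methylbenzenesulfonate | C[C@@](O)(CCCCCCCC=C)COS(=O)(=O)c1ccc(C)cc1 | intermediate (not isolated)
9 | (2R)-2-methyl-2-(non-8-en-1-yl)oxirane | C[C@@]1(CCCCCCCC=C)CO1 | intermediate
10 | 2-[(4S)-2,2-dimethyl-5-oxo-1,3-dioxolan-4-yl]acetic acid (acetonide of L-malic acid) | CC1(C)O[C@@H](CC(=O)O)C(=O)O1 | starting material
11 | methyl 2-[(4S)-2,2-dimethyl-5-oxo-1,3-dioxolan-4-yl]acetate | CC1(C)O[C@@H](CC(=O)OC)C(=O)O1 | intermediate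
12 | methyl (3S)-3-hydroxy-4-[methoxy(methyl)amino]-4-oxobutanoate | CON(C)C(=O)[C@@H](O)CC(=O)OC | intermediate
13 | methyl (3S)-3-hydroxy-4-oxopentanoate | CC(=O)[C@@H](O)CC(=O)OC | intermediate
14 | lithium (2S)-1-lithio-2-methylundec-10-en-2-olate | [Li]C[C@@](C)(CCCCCCCC=C)O[Li] | intermediate (not isolated)
15 | methyl (3S)-3-[(chloromagnesio)oxy]-4-oxopentanoate | CC(=O)[C@@H](O[Mg]Cl)CC(=O)OC | intermediate (not isolated)
16 | methyl (3S,4S,6R)-3,4,6-trihydroxy-4,6-dimethylpentadec-14-enoate (present as its Li/Mg alkoxides) | C[C@@](O)(CCCCCCCC=C)C[C@](C)(O)[C@@H](O)CC(=O)OC | intermediate (not isolated)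
17 | (4S,5S)-4-hydroxy-5-[(2R)-2-hydroxy-2-methylundec-10-en-1-yl]-5-methyloxolan-2-one | C[C@@](O)(CCCCCCCC=C)C[C@]1(C)OC(=O)C[C@@H]1O | intermediate
18 | 4-iodophenol | Oc1ccc(I)cc1 | starting material
19 | (4S,5S)-5-[(2R)-11-(9-borabicyclo[3.3.1]nonan-9-yl)-2-hydroxy-2-methylundecyl]-4-hydroxy-5-methyloxolan-2-one | C[C@@](O)(CCCCCCCCCB1C2CCCC1CCC2)C[C@]1(C)OC(=O)C[C@@H]1O | intermediate (not isolated)
20 | (4S,5S)-4-hydroxy-5-[(2R)-2-hydroxy-11-(4-hydroxyphenyl)-2-methylundecyl]-5-methyloxolan-2-one | C[C@@](O)(CCCCCCCCCc1ccc(O)cc1)C[C@]1(C)OC(=O)C[C@@H]1O | target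

**Step count and risks**
Total steps: 10. Longest linear sequence: 7 (steps 1, 2, 3, 4, 5, 9, 10).

Step 3 (the proposed new step) may fail because the stabilised dioxolanyl radical adds only slowly to an unactivated alkene, so reduction back to 3 (recyclable), dimerisation or hydrosilylation of the diene may dominate. The fallback uses known chemistry and sets out from 3, replacing steps 2 and 3. Commercial 9-bromonon-1-ene is converted with NaI in acetone into 9-iodonon-1-ene F1. Compound 3 is deprotonated with LiN(iPr)2 in THF at −78 °C to lithium (2S)-2-tert-butyl-5-methyl-1,3-dioxol-4-olate F2, which is alkylated by F1 (DMPU, −78 → −30 °C). This is the established self-regeneration alkylation: the electrophile enters anti to the tert-butyl group, and the route is rejoined at 6.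

Step 9 may fail through enolisation of the sensitive ketone 13 by the basic dianion, through reduction of 13 by surplus radical anion, or through incomplete chelation control. The fallback drops the reductive epoxide opening and sets out from 7. I2, PPh3 and imidazole in CH2Cl2 at 0 °C give (2R)-1-iodo-2-methylundec-10-en-2-ol F3. MeLi (1.0 equiv) then t-BuLi (2.1 equiv) in Et2O at −78 °C give 14 by iodine–lithium exchange with no reducing agent present. Anhydrous CeCl3 in THF at −78 °C converts 14 into the non-basic, oxophilic dichloro[(2R)-2-(lithiooxy)-2-methylundec-10-en-1-yl]cerium F4. F4 is added to 15 and, after the same work-up through 16, the route is rejoined at 17.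

Step 10 may fail because hydroboration and coupling are run on a substrate with two free hydroxyls and a β-hydroxy lactone that can eliminate under base, with a free phenol as partner. The fallback avoids boron and base and sets out from 17. Cross-metathesis with commercial 1-(benzyloxy)-4-ethenylbenzene (3 equiv, second-generation Hoveyda–Grubbs catalyst, CH2Cl2, 40 °C) gives (4S,5S)-5-[(2R,10E)-11-[4-(benzyloxy)phenyl]-2-hydroxy-2-methylundec-10-en-1-yl]-4-hydroxy-5-methyloxolan-2-one F5. The terminal CH2 of 17 leaves as ethene and is replaced by the styrene carbon, so the chain length is unchanged. H2 over Pd/C in EtOAc at 25 °C then reduces the alkene and cleaves the benzyl ether, and the route is rejoined at 20.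

**Further compounds**
F1 | step 3 | 9-iodonon-1-ene | ICCCCCCCC=C
F2 | step 3 | lithium (2S)-2-tert-butyl-5-methyl-1,3-dioxol-4-olate | CC1=C(O[Li])O[C@@H](C(C)(C)C)O1
F3 | step 9 | (2R)-1-iodo-2-methylundec-10-en-2-ol | C[C@@](O)(CCCCCCCC=C)CI
F4 | step 9 | dichloro[(2R)-2-(lithiooxy)-2-methylundec-10-en-1-yl]cerium | [Li]O[C@](C)(CCCCCCCC=C)C[Ce](Cl)Cl
F5 | step 10 | (4S,5S)-5-[(2R,10E)-11-[4-(benzyloxy)phenyl]-2-hydroxy-2-methylundec-10-en-1-yl]-4-hydroxy-5-methyloxolan-2-one | C[C@@](O)(CCCCCCC/C=C/c1ccc(OCc2ccccc2)cc1)C[C@]1(C)OC(=O)C[C@@H]1O
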